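**Retrosynthetic overview**
1. Marchantin C ⇐ one hydrogenolysis (two O-benzyl groups, one ring-B C–Cl) of an 18-membered macrocycle. This is the only ring the route forms and it is formed last; rings A–D are all bought as benzene derivatives.
2. Macrocycle ⇐ closure of the ring-A O–ring-B C(aryl) ether bond: the ring-A phenoxide adds to a ring-B aryne set free by fluoride from a 2-(trimethylsilyl)aryl triflate.
3. Enabling feature: in ring B the ether carbon has a C–H neighbour (the pair an aryne turns into C–O and C–H), and the next carbon (meta to the ether O, ortho to the bridge CH2) is a C–H that can carry a removable Cl to steer the addition. On ring A the ether O is flanked by a second O, kept as benzyl ether so that only one phenol is free.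
4. Seco-phenol ⇐ diimide reduction ⇐ Wittig union of a ring A/D/C aldehyde with a ring-B phosphonium salt (from 2-chloro-3-methylphenol: carbamate-directed ortho-silylation, triflation, benzylic bromination).
5. Aldehyde ⇐ Heck coupling of a ring-A styrene with a ring-D bromide, whose ring C–O–ring D ether comes from an SNAr of 3-bromophenol on 3-(benzyloxy)-2-fluorobenzaldehyde.

Key step: step 12

Remark on the chemistry: the target has no stereocentre; the four phenolic starting materials are taken as commercial; the E/Z composition of the alkene made in step 10 is immaterial because step 11 saturates it.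

**Step 1**
Reactants: 1 2-fluoro-3-hydroxybenzaldehyde
Product: 2 3-(benzyloxy)-2-fluorobenzaldehyde
Conditions: BnBr, K2CO3, DMF, rt
Reagents that add atoms: benzyl bromide, BrCc1ccccc1
Why: Williamson ether synthesis, in which the potassium phenoxide displaces bromide at the benzylic carbon (SN2) while the aldehyde and the aryl fluoride stay untouched.

**Step 2**
Reactants: 2 3-(benzyloxy)-2-fluorobenzaldehyde; 3 3-bromophenol
Product: 4 3-(benzyloxy)-2-(3-bromophenoxy)benzaldehyde
Conditions: K2CO3, DMF, 130 °C
Reagents that add atoms: none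
Why: Nucleophilic aromatic substitution (SNAr), in which the ortho-formyl group stabilises the Meisenheimer adduct and fluoride leaves, while the aryl bromide is inert without a metal catalyst.

**Step 3**
Reactants: 5 4-(benzyloxy)-3-hydroxybenzaldehyde
Product: 6 2-(benzyloxy)-5-ethenylphenol
Conditions: Ph3PCH3Br (2.5 equiv), KOtBu (2.5 equiv), THF, 0 °C → rt
Reagents that add atoms: methyltriphenylphosphonium bromide, C[P+](c1ccccc1)(c1ccccc1)c1ccccc1.[Br-]
Why: Wittig methylenation, run with excess ylide because one equivalent is consumed by the phenol, whose meta-phenoxide is not conjugated to the aldehyde and so does not deactivate it.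

**Step 4**
Reactants: 4 3-(benzyloxy)-2-(3-bromophenoxy)benzaldehyde; 6 2-(benzyloxy)-5-ethenylphenol
Product: 7 3-(benzyloxy)-2-{3-[(E)-2-(4-(benzyloxy)-3-hydroxyphenyl)ethenyl]phenoxy}benzaldehyde
Conditions: Pd(OAc)2 (5 mol %), P(o-tol)3, Et3N, DMF, 100 °C
Reagents that add atoms: none
Why: Mizoroki–Heck reaction, in which oxidative addition of the aryl bromide to zerovalent palladium, insertion at the terminal alkene carbon and syn β-hydride elimination should give the E-stilbene, with aldehyde and free phenol tolerated.

**Step 5**
Reactants: 8 2-chloro-3-methylphenol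
Product: 9 2-chloro-3-methylphenyl N-(propan-2-yl)carbamate
Conditions: iPrNCO, Et3N (0.2 equiv), CH2Cl2, rt
Reagents that add atoms: isopropyl isocyanate, CC(C)N=C=O
Why: Base-catalysed addition of the phenol to the isocyanate gives the N-monoalkyl carbamate, which later serves as ortho-directing group and as a base-cleavable phenol mask.

**Step 6**
Reactants: 9 2-chloro-3-methylphenyl N-(propan-2-yl)carbamate
Product: 13 2-chloro-3-methyl-6-(trimethylsilyl)phenyl N-(propan-2-yl)carbamate, via N-silyl carbamate 10 (not isolated), via aryllithium 11 (not isolated), via disilyl carbamate 12 (not isolated)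
Conditions: TBSOTf (1.1 equiv), TMEDA, Et2O, 0 °C → rt; then nBuLi (2 equiv), TMEDA, −78 °C; then Me3SiCl, −78 °C → rt; aq NaHSO4 work-up
Reagents that add atoms: chlorotrimethylsilane, C[Si](C)(C)Cl
Why: Directed ortho-metalation, in which N-silylation masks the N–H, the carbamate directs lithiation to its only free ortho position (the other is blocked by chlorine), Me3SiCl traps the aryllithium and the acidic work-up cleaves the N–Si bond.

**Step 7**
Reactants: 13 2-chloro-3-methyl-6-(trimethylsilyl)phenyl N-(propan-2-yl)carbamate
Product: 15 2-chloro-3-methyl-6-(trimethylsilyl)phenyl trifluoromethanesulfonate, via silylphenol 14 (not isolated)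
Conditions: Et2NH, DBU, MeCN, 40 °C; then PhNTf2, rt
Reagents that add atoms: N-phenylbis(trifluoromethanesulfonimide), O=S(=O)(N(c1ccccc1)S(=O)(=O)C(F)(F)F)C(F)(F)F
Why: E1cB cleavage of the N-monoalkyl carbamate by DBU (the expelled isocyanate is caught by Et2NH) followed by O-sulfonylation of the liberated phenoxide in the same flask, a standard entry to 2-(trimethylsilyl)aryl triflates.

**Step 8**
Reactants: 15 2-chloro-3-methyl-6-(trimethylsilyl)phenyl trifluoromethanesulfonate
Product: 16 3-(bromomethyl)-2-chloro-6-(trimethylsilyl)phenyl trifluoromethanesulfonate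
Conditions: NBS, AIBN (cat.), PhCF3, 80 °C
Reagents that add atoms: N-bromosuccinimide, O=C1CCC(=O)N1Br
Why: Wohl–Ziegler radical bromination at the only benzylic C–H position, the chloro- and triflyloxy-substituted ring being too electron-poor for ring bromination or ipso-bromodesilylation.

**Step 9**
Reactants: 16 3-(bromomethyl)-2-chloro-6-(trimethylsilyl)phenyl trifluoromethanesulfonate
Product: 17 {[2-chloro-3-(trifluoromethanesulfonyloxy)-4-(trimethylsilyl)phenyl]methyl}triphenylphosphonium bromide
Conditions: PPh3, toluene, 90 °C
Reagents that add atoms: triphenylphosphine, c1ccc(cc1)P(c1ccccc1)c1ccccc1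
Why: SN2 quaternisation of triphenylphosphine by the benzylic bromide under neutral conditions that leave the silyl/triflate pair intact.

**Step 10**
Reactants: 7 stilbene aldehyde; 17 ring-B phosphonium bromide
Product: 19 bis-stilbene silyl triflate (E/Z mixture at the new ring B/ring C alkene), via phosphorus ylide 18 (not isolated)
Conditions: LiN(SiMe3)2 (2.3 equiv), THF, −78 → 0 °C
Reagents that add atoms: none
Why: Wittig olefination of the non-enolisable aldehyde with the semi-stabilised benzylic ylide, the extra equivalent of amide base holding the phenol as lithium phenoxide; the triflate has no ortho hydrogen and no fluoride is present, so the aryne precursor should survive.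

**Step 11**
Reactants: 19 bis-stilbene silyl triflate
Product: 20 seco-phenol: 2-chloro-3-[2-(3-(benzyloxy)-2-{3-[2-(4-(benzyloxy)-3-hydroxyphenyl)ethyl]phenoxy}phenyl)ethyl]-6-(trimethylsilyl)phenyl trifluoromethanesulfonate
Conditions: TsNHNH2 (excess, in portions), NaOAc, DME/H2O, reflux
Reagents that add atoms: none
Why: Diimide reduction (concerted syn transfer of two hydrogens from HN=NH generated by thermolysis of the sulfonyl hydrazide) should saturate both stilbene double bonds without hydrogenolysis of the benzyl ethers, the C–Cl bond or the triflate.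

**Step 12**
Reactants: 20 seco-phenol silyl triflate
Product: 22 ring-B chloro di-O-benzyl marchantin C, via aryne 21 (not isolated)
Conditions: CsF (5 equiv), MeCN, 60 °C; 20 added by syringe pump over 12 h to about 1 mM final concentration
Reagents that add atoms: none
Why: Proposed new method: fluoride attacks the C–SiMe3 group of ring B and the resulting aryl anion expels the neighbouring triflate to give 3-chloroaryne 21, whose triple bond lies between the former C–Si and C–OTf carbons and is flanked by the C–Cl carbon; the cesium phenoxide of ring A adds to the aryne carbon remote from chlorine and the aryl anion left next to chlorine is protonated by the phenol/HF pool, so the O–C(aryl) bond para to the ethylene bridge is formed. The closest known reaction type is the intermolecular O-arylation of phenols by 2-(trimethylsilyl)aryl triflates with CsF in MeCN, together with the meta-selective addition of nucleophiles to 3-haloarynes; what is new is its use as a macrocyclisation. The 18-membered ring closes by intramolecular nucleophilic addition in the plane of ring B, the attacked aryne carbon becoming a ring member and its partner ending as C–H. No stereocentre is formed. The step needs regioselectivity across the triple bond, O- rather than C-arylation, reaction at the right oxygen, and ring closure rather than oligomerisation: the inductively withdrawing C–Cl bond distorts the aryne so that the remote carbon is the more electrophilic one and the developing negative charge sits next to chlorine, the cesium phenoxide in MeCN reacts at oxygen, the second ring-A oxygen is benzylated, and slow addition keeps the reactive species dilute.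

**Step 13**
Reactants: 22 ring-B chloro di-O-benzyl marchantin C
Product: 23 marchantin C
Conditions: H2 (3 bar), 10% Pd/C, NaOAc, MeOH/THF, rt → 40 °C
Reagents that add atoms: none
Why: Heterogeneous catalytic hydrogenolysis over palladium cleaves both benzylic C–O bonds and, with acetate as HCl acceptor, the aryl C–Cl bond (hydrodechlorination), while the diaryl ethers and bibenzyl bridges are inert.

**Compound list**
1 | 2-fluoro-3-hydroxybenzaldehyde | O=Cc1cccc(O)c1F | starting material
2 | 3-(benzyloxy)-2-fluorobenzaldehyde | O=Cc1cccc(OCc2ccccc2)c1F | intermediate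
3 | 3-bromophenol | Oc1cccc(Br)c1 | starting material
4 | 3-(benzyloxy)-2-(3-bromophenoxy)benzaldehyde | O=Cc1cccc(OCc2ccccc2)c1Oc1cccc(Br)c1 | intermediate
5 | 4-(benzyloxy)-3-hydroxybenzaldehyde | O=Cc1ccc(OCc2ccccc2)c(O)c1 | starting material
6 | 2-(benzyloxy)-5-ethenylphenol | C=Cc1ccc(OCc2ccccc2)c(O)c1 | intermediate
7 | 3-(benzyloxy)-2-{3-[(E)-2-(4-(benzyloxy)-3-hydroxyphenyl)ethenyl]phenoxy}benzaldehyde | O=Cc1cccc(OCc2ccccc2)c1Oc1cccc(/C=C/c2ccc(OCc3ccccc3)c(O)c2)c1 | intermediate
8 | 2-chloro-3-methylphenol | Cc1cccc(O)c1Cl | starting material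
9 | 2-chloro-3-methylphenyl N-(propan-2-yl)carbamate | Cc1cccc(OC(=O)NC(C)C)c1Cl | intermediate
10 | 2-chloro-3-methylphenyl N-[tert-butyl(dimethyl)silyl]-N-(propan-2-yl)carbamate (not isolated) | Cc1cccc(OC(=O)N(C(C)C)[Si](C)(C)C(C)(C)C)c1Cl | intermediate
11 | 6-lithio derivative of 10 (not isolated) | Cc1ccc([Li])c(OC(=O)N(C(C)C)[Si](C)(C)C(C)(C)C)c1Cl | intermediate
12 | 2-chloro-3-methyl-6-(trimethylsilyl)phenyl N-[tert-butyl(dimethyl)silyl]-N-(propan-2-yl)carbamate (not isolated) | Cc1ccc([Si](C)(C)C)c(OC(=O)N(C(C)C)[Si](C)(C)C(C)(C)C)c1Cl | intermediate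
13 | 2-chloro-3-methyl-6-(trimethylsilyl)phenyl N-(propan-2-yl)carbamate | Cc1ccc([Si](C)(C)C)c(OC(=O)NC(C)C)c1Cl | intermediate
14 | 2-chloro-3-methyl-6-(trimethylsilyl)phenol (not isolated) | Cc1ccc([Si](C)(C)C)c(O)c1Cl | intermediate
15 | 2-chloro-3-methyl-6-(trimethylsilyl)phenyl trifluoromethanesulfonate | Cc1ccc([Si](C)(C)C)c(OS(=O)(=O)C(F)(F)F)c1Cl | intermediate
16 | 3-(bromomethyl)-2-chloro-6-(trimethylsilyl)phenyl trifluoromethanesulfonate | BrCc1ccc([Si](C)(C)C)c(OS(=O)(=O)C(F)(F)F)c1Cl | intermediate
17 | {[2-chloro-3-(trifluoromethanesulfonyloxy)-4-(trimethylsilyl)phenyl]methyl}triphenylphosphonium bromide | [Br-].Clc1c(C[P+](c2ccccc2)(c2ccccc2)c2ccccc2)ccc([Si](C)(C)C)c1OS(=O)(=O)C(F)(F)F | intermediate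
18 | ylide of 17: [2-chloro-3-(trifluoromethanesulfonyloxy)-4-(trimethylsilyl)benzylidene]triphenylphosphorane (not isolated) | Clc1c(C=P(c2ccccc2)(c2ccccc2)c2ccccc2)ccc([Si](C)(C)C)c1OS(=O)(=O)C(F)(F)F | intermediate
19 | 2-chloro-3-[2-(3-(benzyloxy)-2-{3-[(E)-2-(4-(benzyloxy)-3-hydroxyphenyl)ethenyl]phenoxy}phenyl)ethenyl]-6-(trimethylsilyl)phenyl trifluoromethanesulfonate, E/Z mixture at the ring B/ring C alkene | Oc1cc(/C=C/c2cccc(Oc3c(C=Cc4ccc([Si](C)(C)C)c(OS(=O)(=O)C(F)(F)F)c4Cl)cccc3OCc3ccccc3)c2)ccc1OCc1ccccc1 | intermediate
20 | 2-chloro-3-[2-(3-(benzyloxy)-2-{3-[2-(4-(benzyloxy)-3-hydroxyphenyl)ethyl]phenoxy}phenyl)ethyl]-6-(trimethylsilyl)phenyl trifluoromethanesulfonate | Oc1cc(CCc2cccc(Oc3c(CCc4ccc([Si](C)(C)C)c(OS(=O)(=O)C(F)(F)F)c4Cl)cccc3OCc3ccccc3)c2)ccc1OCc1ccccc1 | intermediate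
21 | 3-chloroaryne of 20: ring B with a triple bond between the former C–Si and C–OTf carbons, Cl on the next carbon, bridge CH2 on the one after (not isolated) | Oc1cc(CCc2cccc(Oc3c(CCC4=C(Cl)C#CC=C4)cccc3OCc3ccccc3)c2)ccc1OCc1ccccc1 | intermediate
22 | ring-B chloro di-O-benzyl marchantin C: the 18-membered macrocycle with benzyl ethers on the ring-A and ring-C oxygens and Cl on ring B ortho to the bridge CH2, meta to the new ether oxygen | C(c1ccccc1)Oc1ccc2cc1Oc1ccc(c(Cl)c1)CCc1cccc(OCc3ccccc3)c1Oc1cccc(c1)CC2 | intermediate
23 | marchantin C | Oc1ccc2cc1Oc1ccc(cc1)CCc1cccc(O)c1Oc1cccc(c1)CC2 | target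

**Step count and risks**
Total steps: 13. Longest linear sequence: 9 steps (steps 5–13, from 8 to 23).

Steps most likely to fail:

1. Step 12 (Proposed new method). The aryne may be captured between molecules (oligomers), by fluoride or at a phenoxide carbon faster than the ring closes, or the ortho-chloroaryl anion may lose chloride before it is protonated. The fallback uses known chemistry, a copper-mediated intramolecular Ullmann etherification that closes the same O–C bond. It sets out from 7: Wittig olefination with commercial (4-bromobenzyl)triphenylphosphonium bromide (LiN(SiMe3)2, THF) should give the bromo bis-stilbene F1; diimide reduction as in step 11 gives the bromo seco-phenol F2; CuO, K2CO3, pyridine, reflux, high dilution should close the ring to marchantin C di-O-benzyl ether F3; H2, Pd/C, EtOAc/MeOH then removes the benzyl groups and the route is rejoined at 23.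

2. Step 11. Hydrogen transfer to two 1,2-diarylethenes may stay incomplete, and prolonged heating in aqueous acetate may erode the silyl/triflate pair. The fallback builds the ring A/ring D bridge already saturated and hydrogenates the single remaining alkene catalytically. It sets out from 6 and 4: hydroboration of 6 with 9-BBN (2.2 equiv, one equivalent being taken up by the phenol) gives the alkylborane F4 (used in solution); B-alkyl Suzuki–Miyaura coupling with 4 (Pd(dppf)Cl2, aq K3PO4, DMF, 60 °C) gives the saturated aldehyde F5; Wittig olefination with 17 as in step 10 gives the mono-stilbene F6; H2 (1 atm), RhCl(PPh3)3 (cat.), benzene/EtOH, rt saturates it, and the route is rejoined at 20.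

3. Step 13. Hydrodechlorination of the ortho-alkyl aryl chloride may stall once the phenols are free and bind to the catalyst, and forcing conditions risk ring saturation. The fallback separates the two events. It sets out from 22: BCl3, pentamethylbenzene, CH2Cl2, −78 °C removes both benzyl groups to give ring-B chloro marchantin C F7; homogeneous reductive dechlorination (Pd(OAc)2 cat., polymethylhydrosiloxane, aq KF, THF, rt) then rejoins the route at 23.

**Further compounds**
F1 | step 12 | 2-(benzyloxy)-5-[(E)-2-(3-{2-(benzyloxy)-6-[2-(4-bromophenyl)ethenyl]phenoxy}phenyl)ethenyl]phenol, E/Z mixture at the bromostyryl alkene | Oc1cc(/C=C/c2cccc(Oc3c(C=Cc4ccc(Br)cc4)cccc3OCc3ccccc3)c2)ccc1OCc1ccccc1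
F2 | step 12 | 2-(benzyloxy)-5-[2-(3-{2-(benzyloxy)-6-[2-(4-bromophenyl)ethyl]phenoxy}phenyl)ethyl]phenol | Oc1cc(CCc2cccc(Oc3c(CCc4ccc(Br)cc4)cccc3OCc3ccccc3)c2)ccc1OCc1ccccc1
F3 | step 12 | marchantin C di-O-benzyl ether | C(c1ccccc1)Oc1ccc2cc1Oc1ccc(cc1)CCc1cccc(OCc3ccccc3)c1Oc1cccc(c1)CC2
F4 | step 11 | B-alkyl-9-BBN adduct of 6, phenol held as its 9-BBN borinate | C(Cc1ccc(OCc2ccccc2)c(OB2C3CCCC2CCC3)c1)B1C2CCCC1CCC2
F5 | step 11 | 3-(benzyloxy)-2-{3-[2-(4-(benzyloxy)-3-hydroxyphenyl)ethyl]phenoxy}benzaldehyde | O=Cc1cccc(OCc2ccccc2)c1Oc1cccc(CCc2ccc(OCc3ccccc3)c(O)c2)c1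
F6 | step 11 | 2-chloro-3-[2-(3-(benzyloxy)-2-{3-[2-(4-(benzyloxy)-3-hydroxyphenyl)ethyl]phenoxy}phenyl)ethenyl]-6-(trimethylsilyl)phenyl trifluoromethanesulfonate, E/Z mixture | Oc1cc(CCc2cccc(Oc3c(C=Cc4ccc([Si](C)(C)C)c(OS(=O)(=O)C(F)(F)F)c4Cl)cccc3OCc3ccccc3)c2)ccc1OCc1ccccc1
F7 | step 13 | ring-B chloro marchantin C (Cl ortho to the bridge CH2 of ring B) | Oc1ccc2cc1Oc1ccc(c(Cl)c1)CCc1cccc(O)c1Oc1cccc(c1)CC2
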